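**Retrosynthetic overview**

1. The target is traced back (acetate, propionate, silyl ether and redox adjustments only) to a ten-membered-ring diketone with a C2 ketone, the 5Z alkene, the butenolide and the cyclohexenone already in place.
2. The ten-membered carbocycle is not closed directly. It grows by two atoms out of an eight-membered cyclic enol ether (ring O, C2, C1, C10, C9, C8, C7, C6; exocyclic C2=C3H2, isopropenyl on C6) through a Claisen ring expansion that trades the O–C6 bond for the C3–C4 bond.
3. Enabling feature: in the ten-membered ring the C2 oxygen is 1,5-related to the C5=C6 alkene (C2(=O)–C3–C4–C5=C6, a γ,δ-unsaturated ketone), C6 is allylic and adjacent to the butenolide carbon C7, and C1 is quaternary, so the exocyclic enol ether cannot isomerise.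
4. The oxocane is closed by O–C2 bond formation (alkynol cycloisomerisation) in a seco compound made by C8–C9 Negishi coupling of a cyclohexenone iodide with a butenolide (tetronate) triflate.
5. Ring order: cyclohexene by Diels–Alder reaction (sets C1, C10, C14) and butenolide by Dieckmann condensation; then the eight-membered oxocane; last the ten-membered carbocycle by ring expansion.

Key step: step 18

Numbering used in names (target numbering): C1 is the quaternary ring-fusion carbon (CH3 = C15). C2(O-propionyl)–C3–C4–C5(CH3 = C16)=C6–C7(O-lactone)–C8–C9–C10 complete the ten-membered ring. C10–C11(CH3 = C20)=C12–C13(=O)–C14(OAc)–C1 is the six-membered ring. C8=C17(CH3 = C18)–C19(=O)–O–C7 is the butenolide.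

Assumption: the (S)-configured oxazaborolidinium catalyst of step 3 is taken to direct the diene to the enal face that gives the enantiomer drawn; if the sense of induction is the opposite, its (R)-enantiomer is used.

**Route**

Step 1
Reactants: 1 (E)-pent-2-enal
Product: 2 (1E,3E)-1-(tert-butyldimethylsilyloxy)penta-1,3-diene
Conditions: TBSOTf, Et3N, Et2O, 0 °C to 23 °C
Reagents that add atoms: tert-butyldimethylsilyl triflate, CC(C)(C)[Si](C)(C)OS(=O)(=O)C(F)(F)F
Why: Silyl dienol ether formation by γ-deprotonation of the O-silylated enal should give mainly the extended (1E,3E) isomer, and the minor Z isomers do not take part in step 3.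

Step 2
Reactants: 3 2-methyl-2-vinyloxirane
Product: 4 (E)-4-chloro-2-methylbut-2-enal
Conditions: CuCl2·2H2O, LiCl, EtOAc, 80 °C
Reagents that add atoms: copper dichloride, [Cu+2].[Cl-].[Cl-]
Why: Oxidative chlorination of a diene monoepoxide: chloride opens the vinyl epoxide at the vinyl terminus (SN2′) to the (E)-chloro allylic alcohol, which divalent copper oxidises in the same flask to the enal.

Step 3
Reactants: 2 (1E,3E)-1-(tert-butyldimethylsilyloxy)penta-1,3-diene; 4 (E)-4-chloro-2-methylbut-2-enal
Product: 5 2-(tert-butyldimethylsilyloxy)-6-(chloromethyl)-1,5-dimethylcyclohex-3-ene-1-carbaldehyde (CHO cis to OTBS and trans to CH2Cl; 5-methyl cis to OTBS; ring carbons are C1/C14/C13/C12/C11/C10 of the target)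
Conditions: (S)-o-tolyl-CBS-oxazaborolidine (20 mol%), Tf2NH (16 mol%), 2 (2 equiv), CH2Cl2, −78 to −40 °C
Reagents that add atoms: none
Why: Catalytic enantioselective Diels–Alder reaction in which the 1-silyloxy group directs the "ortho" orientation (C14 to the formyl-bearing C1, C11 to C10), the formyl group reacts endo and both partners add suprafacially, which fixes OTBS cis to CHO, CH2Cl trans to CHO (cis to the C1 methyl) and the C11 methyl cis to OTBS, while the chiral oxazaborolidinium Lewis acid selects the enal face and so the absolute configuration at C1, C10 and C14.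

Step 4
Reactants: 5 cycloadduct aldehyde
Product: 6 tert-butyl{[6-(chloromethyl)-1-ethynyl-1,5-dimethylcyclohex-3-en-2-yl]oxy}dimethylsilane (stereocentres as in 5)
Conditions: dimethyl (1-diazo-2-oxopropyl)phosphonate, K2CO3, MeOH, 0 °C to 23 °C
Reagents that add atoms: dimethyl (1-diazo-2-oxopropyl)phosphonate, CC(=O)C(=[N+]=[N-])P(=O)(OC)OC
Why: Seyferth–Gilbert homologation in the Ohira–Bestmann version converts the non-enolisable neopentyl aldehyde (C2) into the terminal alkyne C2≡C3 through an alkylidene carbene and 1,2-hydrogen shift, without touching a stereocentre.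

Step 5
Reactants: 6 cyclohexenyl alkyne
Product: 8 6-(tert-butyldimethylsilyloxy)-4-(chloromethyl)-5-ethynyl-3,5-dimethylcyclohex-2-en-1-one (CH2Cl cis to the 5-methyl; OTBS cis to ethynyl), via allylic hydroperoxide 7 (not isolated)
Conditions: O2, tetraphenylporphyrin (cat.), visible light, Ac2O, pyridine, DMAP (cat.), CH2Cl2, 0 °C to 23 °C
Reagents that add atoms: dioxygen, O=O
Why: Schenck ene reaction followed by Kornblum–DeLaMare dehydration: singlet oxygen should attack the alkene face anti to OTBS and the C11 methyl, bond to C13 and abstract the tertiary allylic hydrogen at C11 (not the deactivated hydrogen geminal to OTBS), and the C13 hydroperoxide is dehydrated to the 3-methyl enone.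

Step 6
Reactants: 8 chloromethyl enone
Product: 9 6-(tert-butyldimethylsilyloxy)-5-ethynyl-4-(iodomethyl)-3,5-dimethylcyclohex-2-en-1-one
Conditions: NaI, butanone, 80 °C
Reagents that add atoms: sodium iodide, [Na+].[I-]
Why: Finkelstein halide exchange (SN2 at the primary carbon C9), driven by precipitation of sodium chloride, gives the iodide needed for zinc insertion.

Step 7
Reactants: 10 (S)-2,2-dimethyl-1,3-dioxolane-4-carbaldehyde
Product: 11 (R)-1-[(S)-2,2-dimethyl-1,3-dioxolan-4-yl]-2-methylprop-2-en-1-ol
Conditions: CH2=C(CH3)MgBr, THF, −78 °C; aqueous NH4Cl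
Reagents that add atoms: isopropenylmagnesium bromide, C=C(C)[Mg]Br
Why: Grignard addition under Felkin–Anh (non-chelation) control should favour the anti adduct, which sets the sacrificial carbinol centre C6 (R) next to the future C7; the minor syn isomer is removed by chromatography.

Step 8
Reactants: 11 anti allylic alcohol
Product: 12 (4S)-4-[(1R)-1-(4-methoxybenzyloxy)-2-methylprop-2-enyl]-2,2-dimethyl-1,3-dioxolane
Conditions: NaH, 4-methoxybenzyl chloride, Bu4NI (cat.), DMF, 0 °C to 23 °C
Reagents that add atoms: 4-methoxybenzyl chloride, COc1ccc(CCl)cc1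
Why: Williamson etherification of the sodium alkoxide protects O6 with a group that is later removed oxidatively in the presence of the silyl ether.

Step 9
Reactants: 12 PMB ether acetonide
Product: 13 (2S,3R)-3-(4-methoxybenzyloxy)-4-methylpent-4-ene-1,2-diol
Conditions: AcOH/H2O 4:1, 40 °C
Reagents that add atoms: none
Why: Acid-catalysed acetal hydrolysis frees the 1,2-diol while the allylic PMB ether survives aqueous acetic acid.

Step 10
Reactants: 13 diol
Product: 14 (2R,3R)-2-hydroxy-3-(4-methoxybenzyloxy)-4-methylpent-4-enoic acid
Conditions: TEMPO (cat.), NaOCl (cat.), NaClO2, phosphate buffer pH 6.7, MeCN, 35 °C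
Reagents that add atoms: sodium chlorite, [Na+].[O-]Cl=O
Why: Nitroxyl-catalysed oxidation: the oxoammonium ion oxidises the primary alcohol much faster than the secondary one and chlorite takes the aldehyde on to the acid (C8) under buffered conditions that should not epimerise C7.

Step 11
Reactants: 14 α-hydroxy acid
Product: 15 methyl (2R,3R)-2-hydroxy-3-(4-methoxybenzyloxy)-4-methylpent-4-enoate
Conditions: MeI, KHCO3, DMF, 23 °C
Reagents that add atoms: iodomethane, CI
Why: SN2 O-alkylation of the carboxylate; the weak base leaves the hydroxyl and C7 untouched.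

Step 12
Reactants: 15 α-hydroxy ester
Product: 16 methyl (2R,3R)-3-(4-methoxybenzyloxy)-4-methyl-2-(propanoyloxy)pent-4-enoate
Conditions: (EtCO)2O, Et3N, DMAP (cat.), CH2Cl2, 0 °C to 23 °C
Reagents that add atoms: propionic anhydride, CCC(=O)OC(=O)CC
Why: DMAP-catalysed acylation installs on O7 the three carbons (C19, C17, C18) of the butenolide.

Step 13
Reactants: 16 α-propanoyloxy ester
Product: 17 (5R)-4-hydroxy-5-[(1R)-1-(4-methoxybenzyloxy)-2-methylprop-2-enyl]-3-methylfuran-2(5H)-one
Conditions: KOtBu (2.2 equiv), THF, 0 °C; 1 M HCl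
Reagents that add atoms: none
Why: Dieckmann condensation: the propionate enolate (C17) acylates the methyl ester carbon (C8) in a 5-exo-trig closure of the butenolide ring, and the product is held as its vinylogous carboxylate, which protects C7 from epimerisation.

Step 14
Reactants: 17 tetronic acid
Product: 18 (5R)-5-[(1R)-1-(4-methoxybenzyloxy)-2-methylprop-2-enyl]-3-methyl-2-oxo-2,5-dihydrofuran-4-yl trifluoromethanesulfonate
Conditions: Tf2O, iPr2NEt, CH2Cl2, −78 °C
Reagents that add atoms: trifluoromethanesulfonic anhydride, O=S(=O)(OS(=O)(=O)C(F)(F)F)C(F)(F)F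
Why: O-sulfonylation of the vinylogous acid gives the enol triflate that makes C8 an electrophile for cross-coupling.

Step 15
Reactants: 9 iodomethyl enone; 18 butenolide triflate
Product: 20 seco PMB ether (cyclohexenone C10–CH2(C9)–C8 butenolide; PMB on O6), via alkylzinc iodide 19 (not isolated)
Conditions: Zn dust (activated), LiCl, THF, 30 °C; then 18, PdCl2(dppf) (5 mol%), THF/NMP, 45 °C
Reagents that add atoms: none
Why: Negishi coupling: zinc inserts into the primary C–I bond (enone, silyl ether and terminal alkyne are tolerated by alkylzinc halides) and zerovalent palladium formed in situ joins sp3 carbon C9 to the enol triflate carbon C8 under neutral conditions that leave C7 untouched.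

Step 16
Reactants: 20 seco PMB ether
Product: 21 seco alkynol (free 6-OH; isopropenyl on C6; ethynyl on C1)
Conditions: DDQ, CH2Cl2/pH 7 buffer 10:1, 0 °C
Reagents that add atoms: none
Why: Oxidative cleavage of the p-methoxybenzyl ether (hydride abstraction by DDQ, hydrolysis of the oxocarbenium ion) frees the C6 hydroxyl while silyl ether, alkyne, enone and butenolide are inert.

Step 17
Reactants: 21 seco alkynol
Product: 22 2-methyleneoxocane (eight-membered cyclic enol ether O–C2(=C3H2)–C1–C10–C9–C8–C7–C6 fused to the cyclohexenone at C1–C10 and to the butenolide at C7–C8; (6R)-isopropenyl)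
Conditions: [(2-biphenylyl)(tBu)2P]Au(NCMe)SbF6 (5 mol%), 4 Å molecular sieves, CH2Cl2 (0.005 M), 23 °C; filtration through Et3N-deactivated basic alumina
Reagents that add atoms: none
Why: Proposed new method: cationic monovalent gold activates the terminal alkyne as a π-complex, the C6 hydroxyl adds anti at the internal carbon C2 (Markovnikov, 8-exo-dig) and protodeauration releases the exocyclic enol ether, which cannot isomerise into the ring because C1 is quaternary; the closure is helped by two rigid elements in the tether (the trans-disubstituted cyclohexenone bond C1–C10 and the butenolide bond C7–C8), the bulky silyl ether and the bridgehead-like enone carbonyl cannot add to the alkyne, and high dilution suppresses intermolecular addition. Closest known reaction type: gold-catalysed hydroalkoxylation of terminal alkynes, known intramolecularly for 2-methylene five- to seven-membered oxacycles and intermolecularly for allylic alcohols (where Claisen rearrangement follows); the exo-dig closure of an eight-membered ring is the untested element.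

Step 18
Reactants: 22 2-methyleneoxocane
Product: 23 ten-membered-ring diketone (C2 ketone; 5Z alkene; C13 enone; 14-OTBS; butenolide)
Conditions: toluene (0.01 M), solid K2CO3 (acid scavenger), sealed tube, 120 °C
Reagents that add atoms: none
Why: Thermal [3,3]-sigmatropic (Claisen) rearrangement of the cyclic allyl vinyl ether C3=C2–O–C6–C5=C4: the O–C6 bond breaks as C3–C4 forms, so the eight-membered oxocane (O, C2, C1, C10, C9, C8, C7, C6) expands by two atoms to the ten-membered carbocycle C1–C10 and its oxygen leaves the ring as the C2 carbonyl. The closest known reaction type is the Claisen ring expansion of 2-methylene-6-vinyltetrahydropyrans and 2-methylene-7-vinyloxepanes to cyclooct-4-enones and cyclonon-4-enones. The ten-membered ring is closed by suprafacial C3–C4 bonding in a bridged, chair-like six-centre transition state that zips the exocyclic carbon C3 to C4 across the oxocane, with no ionic or radical intermediate. No new stereocentre arises; the sacrificial centre C6 is translated into olefin geometry: the eight-membered ring can only span a gauche O–C6–C7 arrangement, which places C7 pseudo-axial in the chair and should give the 5Z alkene, and the (6R) configuration (C6–O anti to the C7–O bond) lets H7 rather than a heavier group eclipse the developing double bond. The selectivity needed is Z over E and [3,3] shift over ionisation or hydrolysis of the enol ether; it is secured by the ring constraint just described, by the acid-free non-polar medium and by quaternary C1, which excludes enol-ether isomerisation. The driving force is C=O formation together with release of the transannular strain of the oxocane.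

Step 19
Reactants: 23 ten-membered-ring diketone
Product: 24 (2S,13R)-2,13-diol (14-OTBS; 5Z; butenolide)
Conditions: (R)-2-methyl-CBS-oxazaborolidine (2 equiv), catecholborane, toluene, −78 to −30 °C; MeOH, pH 7 buffer
Reagents that add atoms: none
Why: Corey–Bakshi–Shibata reduction under reagent control: at C2 the quaternary C1 is the large and C3H2 the small substituent, so the (R)-oxazaborolidine should deliver hydride to give the (2S)-alcohol, and the enone carbonyl C13 is reduced at the same time (its configuration, drawn with OH cis to OTBS, is of no consequence because step 20 removes it).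

Step 20
Reactants: 24 2,13-diol
Product: 25 (2S)-2-hydroxy enone (C13 ketone restored)
Conditions: MnO2 (activated, excess), CH2Cl2, 23 °C
Reagents that add atoms: none
Why: Manganese dioxide oxidises only the allylic alcohol (C13, next to C11=C12) and leaves the saturated neopentyl carbinol C2 untouched.

Step 21
Reactants: 25 2-hydroxy enone
Product: 26 2-O-propanoyl-14-O-TBS intermediate
Conditions: (EtCO)2O, DMAP, pyridine, CH2Cl2, 40 °C
Reagents that add atoms: propionic anhydride, CCC(=O)OC(=O)CC
Why: DMAP-catalysed acylation of the only free hydroxyl installs the C2 propionate with retention.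

Step 22
Reactants: 26 2-O-propanoyl-14-O-TBS intermediate
Product: 27 14-hydroxy enone (2-propionate)
Conditions: HF·pyridine, pyridine/THF, 0 °C to 23 °C
Reagents that add atoms: none
Why: Fluoride-mediated cleavage of the silyl ether under buffered acidic conditions spares both esters, the butenolide and the epimerisable α-ketol centre C14.

Step 23
Reactants: 27 14-hydroxy enone
Product: 28 CNP0109273.3 (target)
Conditions: Ac2O, pyridine, DMAP (cat.), CH2Cl2, 0 °C
Reagents that add atoms: acetic anhydride, CC(=O)OC(C)=O
Why: Acetylation of the secondary α-ketol hydroxyl with retention at C14 completes the target.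

**Compound list**

1 | (E)-pent-2-enal | CC/C=C/C=O | starting material
2 | (1E,3E)-1-(tert-butyldimethylsilyloxy)penta-1,3-diene | C/C=C/C=C/O[Si](C)(C)C(C)(C)C | intermediate
3 | 2-methyl-2-vinyloxirane | CC1(C=C)CO1 | starting material
4 | (E)-4-chloro-2-methylbut-2-enal | O=C/C(C)=C/CCl | intermediate
5 | 2-(tert-butyldimethylsilyloxy)-6-(chloromethyl)-1,5-dimethylcyclohex-3-ene-1-carbaldehyde (CHO cis to OTBS, trans to CH2Cl; 5-Me cis to OTBS) | ClC[C@@H]2[C@@H](C)C=C[C@@H](O[Si](C)(C)C(C)(C)C)[C@]2(C=O)C | intermediate
6 | tert-butyl{[6-(chloromethyl)-1-ethynyl-1,5-dimethylcyclohex-3-en-2-yl]oxy}dimethylsilane | ClC[C@@H]2[C@@H](C)C=C[C@@H](O[Si](C)(C)C(C)(C)C)[C@]2(C#C)C | intermediate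
7 | allylic hydroperoxide (C13–OOH, C11=C12; not isolated) | ClC[C@@H]2C(C)=C[C@H](OO)[C@@H](O[Si](C)(C)C(C)(C)C)[C@]2(C#C)C | intermediate
8 | 6-(tert-butyldimethylsilyloxy)-4-(chloromethyl)-5-ethynyl-3,5-dimethylcyclohex-2-en-1-one | ClC[C@@H]2C(C)=CC(=O)[C@@H](O[Si](C)(C)C(C)(C)C)[C@]2(C#C)C | intermediate
9 | 6-(tert-butyldimethylsilyloxy)-5-ethynyl-4-(iodomethyl)-3,5-dimethylcyclohex-2-en-1-one | IC[C@@H]2C(C)=CC(=O)[C@@H](O[Si](C)(C)C(C)(C)C)[C@]2(C#C)C | intermediate
10 | (S)-2,2-dimethyl-1,3-dioxolane-4-carbaldehyde | O=C[C@@H]1COC(C)(C)O1 | starting material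
11 | (R)-1-[(S)-2,2-dimethyl-1,3-dioxolan-4-yl]-2-methylprop-2-en-1-ol | C=C(C)[C@@H](O)[C@@H]1COC(C)(C)O1 | intermediate
12 | (4S)-4-[(1R)-1-(4-methoxybenzyloxy)-2-methylprop-2-enyl]-2,2-dimethyl-1,3-dioxolane | C=C(C)[C@@H](OCc1ccc(OC)cc1)[C@@H]1COC(C)(C)O1 | intermediate
13 | (2S,3R)-3-(4-methoxybenzyloxy)-4-methylpent-4-ene-1,2-diol | C=C(C)[C@@H](OCc1ccc(OC)cc1)[C@@H](O)CO | intermediate
14 | (2R,3R)-2-hydroxy-3-(4-methoxybenzyloxy)-4-methylpent-4-enoic acid | C=C(C)[C@@H](OCc1ccc(OC)cc1)[C@@H](O)C(=O)O | intermediate
15 | methyl (2R,3R)-2-hydroxy-3-(4-methoxybenzyloxy)-4-methylpent-4-enoate | C=C(C)[C@@H](OCc1ccc(OC)cc1)[C@@H](O)C(=O)OC | intermediate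
16 | methyl (2R,3R)-3-(4-methoxybenzyloxy)-4-methyl-2-(propanoyloxy)pent-4-enoate | C=C(C)[C@@H](OCc1ccc(OC)cc1)[C@@H](OC(=O)CC)C(=O)OC | intermediate
17 | (5R)-4-hydroxy-5-[(1R)-1-(4-methoxybenzyloxy)-2-methylprop-2-enyl]-3-methylfuran-2(5H)-one | C=C(C)[C@@H](OCc1ccc(OC)cc1)[C@H]2OC(=O)C(C)=C2O | intermediate
18 | (5R)-5-[(1R)-1-(4-methoxybenzyloxy)-2-methylprop-2-enyl]-3-methyl-2-oxo-2,5-dihydrofuran-4-yl trifluoromethanesulfonate | C=C(C)[C@@H](OCc1ccc(OC)cc1)[C@H]2OC(=O)C(C)=C2OS(=O)(=O)C(F)(F)F | intermediate
19 | alkylzinc iodide from 9 (not isolated) | I[Zn]C[C@@H]2C(C)=CC(=O)[C@@H](O[Si](C)(C)C(C)(C)C)[C@]2(C#C)C | intermediate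
20 | seco PMB ether (C8–C9 coupled) | C=C(C)[C@@H](OCc1ccc(OC)cc1)[C@H]2OC(=O)C(C)=C2C[C@@H]3C(C)=CC(=O)[C@@H](O[Si](C)(C)C(C)(C)C)[C@]3(C#C)C | intermediate
21 | seco alkynol (free 6-OH) | C=C(C)[C@@H](O)[C@H]2OC(=O)C(C)=C2C[C@@H]3C(C)=CC(=O)[C@@H](O[Si](C)(C)C(C)(C)C)[C@]3(C#C)C | intermediate
22 | 2-methyleneoxocane (eight-membered cyclic enol ether, (6R)-isopropenyl) | C=C(C)[C@@H](O4)[C@H]2OC(=O)C(C)=C2C[C@@H]3C(C)=CC(=O)[C@@H](O[Si](C)(C)C(C)(C)C)[C@]3(C4=C)C | intermediate
23 | ten-membered-ring diketone (C2 and C13 ketones, 5Z, 14-OTBS) | O=C1CC/C(C)=C\[C@H]2OC(=O)C(C)=C2C[C@@H]2C(C)=CC(=O)[C@@H](O[Si](C)(C)C(C)(C)C)[C@@]12C | intermediate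
24 | (2S,13R)-2,13-diol (14-OTBS) | O[C@H]1CC/C(C)=C\[C@H]2OC(=O)C(C)=C2C[C@@H]2C(C)=C[C@@H](O)[C@@H](O[Si](C)(C)C(C)(C)C)[C@@]12C | intermediate
25 | (2S)-2-hydroxy enone (14-OTBS) | O[C@H]1CC/C(C)=C\[C@H]2OC(=O)C(C)=C2C[C@@H]2C(C)=CC(=O)[C@@H](O[Si](C)(C)C(C)(C)C)[C@@]12C | intermediate
26 | 2-O-propanoyl-14-O-TBS intermediate | CCC(=O)O[C@H]1CC/C(C)=C\[C@H]2OC(=O)C(C)=C2C[C@@H]2C(C)=CC(=O)[C@@H](O[Si](C)(C)C(C)(C)C)[C@@]12C | intermediate
27 | 14-hydroxy enone (2-propionate) | CCC(=O)O[C@H]1CC/C(C)=C\[C@H]2OC(=O)C(C)=C2C[C@@H]2C(C)=CC(=O)[C@@H](O)[C@@]12C | intermediate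
28 | CNP0109273.3 | CCC(=O)O[C@H]1CC/C(C)=C\[C@H]2OC(=O)C(C)=C2C[C@@H]2C(C)=CC(=O)[C@@H](OC(C)=O)[C@@]12C | target

**Step count and risks**

Total step count: 23. Longest linear sequence: 17 steps (steps 7 to 23, from compound 10); the cyclohexenone branch is steps 1 to 6.

Steps most likely to fail:

1. Step 17 (proposed new method). The eight-membered ring closure may be too slow, so that intermolecular O–H addition (oligomers) or hydration of the alkyne by adventitious water takes over. The fallback sets out from 21 and comes back at 23. The alkyne is first converted in methanol, by the known intermolecular gold-catalysed hydroalkoxylation (Ph3PAuNTf2 cat., MeOH, 40 °C), into the dimethyl ketal F1. Heating the dimethyl ketal F1 in toluene at 120 °C with a catalytic amount of propanoic acid while methanol is distilled off (ketal-exchange Claisen, Saucy–Marbet conditions) should generate enol ether 22 only in low stationary concentration and drain it irreversibly through the same ring expansion to 23.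

2. Step 18 (key step). A boat-like or tether-equatorial transition state may compete and erode the olefin geometry, or hydrolysis of the enol ether may outrun a sluggish rearrangement. The fallback sets out from 22 and comes back at 23. The rearrangement is accepted with whatever geometry it gives, and material rich in the (5E)-diketone F2 is then equilibrated by reversible thiyl-radical addition (PhSSPh cat., 350 nm light, benzene, 23 °C). This should funnel the more strained E-cyclodecene to the more stable 5Z isomer 23, so that olefin geometry is set thermodynamically and not in the pericyclic step.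

3. Step 3. The face selectivity of the congested cycloaddition may be poor, or the Lewis acid may divert the silyl dienol ether into a vinylogous Mukaiyama aldol addition to the aldehyde. The fallback sets out from 1 and 4 and comes back at 6. The potassium dienolate of 1 (KOtBu, THF, −78 °C) is O-acylated with (S)-O-methylmandeloyl chloride to the chiral dienyl ester F3, whose auxiliary shields one diene face (the enantiomer of the auxiliary is chosen accordingly; (S) is assumed). Its cycloaddition with 4 (EtAlCl2, CH2Cl2, −78 °C) should give the cycloadduct F4 with the same ortho/endo relationships. The Ohira–Bestmann conditions of step 4 (K2CO3, MeOH) then make the alkyne and cleave the mandelate by methanolysis in one operation to the alkynol F5. Silylation (TBSOTf, 2,6-lutidine, CH2Cl2, 0 °C) returns 6.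

**Further compounds**

F1 | step 17 | dimethyl ketal of the C2 methyl ketone derived from 21 | C=C(C)[C@@H](O)[C@H]2OC(=O)C(C)=C2C[C@@H]3C(C)=CC(=O)[C@@H](O[Si](C)(C)C(C)(C)C)[C@]3(C(C)(OC)OC)C
F2 | step 18 | (5E)-isomer of diketone 23 | O=C1CC/C(C)=C/[C@H]2OC(=O)C(C)=C2C[C@@H]2C(C)=CC(=O)[C@@H](O[Si](C)(C)C(C)(C)C)[C@@]12C
F3 | step 3 | (1E,3E)-penta-1,3-dien-1-yl (S)-2-methoxy-2-phenylacetate | C/C=C/C=C/OC(=O)[C@@H](OC)c1ccccc1
F4 | step 3 | cycloadduct aldehyde carrying the (S)-O-methylmandelate on O14 | ClC[C@@H]2[C@@H](C)C=C[C@@H](OC(=O)[C@@H](OC)c3ccccc3)[C@]2(C=O)C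
F5 | step 3 | 6-(chloromethyl)-1-ethynyl-1,5-dimethylcyclohex-3-en-2-ol | ClC[C@@H]2[C@@H](C)C=C[C@@H](O)[C@]2(C#C)C
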